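## Retrosynthetic overview
1. 8 ⇒ 7 + MeOH. The C4–OMe bond is made last by face-selective oxidative para-methoxylation (dearomatisation) of phenol ring A, which sets the quaternary (4R) centre.
2. 7 ⇒ 4. The allyl group comes from O-allylation and an aromatic Claisen shift to the ortho carbon para to OMe.
3. 4 ⇒ 3. The side-chain (R) centre comes from Ir-catalysed asymmetric hydrogenation of an (E)-α-methylstilbene.
4. 3 ⇒ 1 + 2. Mizoroki–Heck coupling of a bromophenol with (E)-methyl isoeugenol.
5. No ring is built. Rings A and B are bought as arenes, and ring A becomes the cyclohexadienone in the last step.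

**Structure read from the SMILES:** (4R)-4-[(2R)-1-(3,4-dimethoxyphenyl)propan-2-yl]-4,5-dimethoxy-2-(prop-2-en-1-yl)cyclohexa-2,5-dien-1-one, C22H28O5.

**Assumption:** the catalyst enantiomers written in steps 2 and 4 are those expected to give the drawn configuration. Both mirror-image catalysts are equally available and would be swapped if the first run shows the opposite sense.

**Abbreviations**
- L* = (S)-4-tert-butyl-2-[2-(di-o-tolylphosphanyl)phenyl]-4,5-dihydrooxazole. This is the ligand enantiomer taken to convert (E)-1,2-diphenylpropene into (R)-1,2-diphenylpropane.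
- BArF = B[3,5-(CF3)2C6H3]4 anion.
- ArI* = (R,R)-2-iodo-1,3-bis[1-(mesitylcarbamoyl)ethoxy]benzene, C[C@@H](Oc1cccc(O[C@H](C)C(=O)Nc2c(C)cc(C)cc2C)c1I)C(=O)Nc1c(C)cc(C)cc1C.

## Route

Step 1
Reactants: 1 4-bromo-3-methoxyphenol; 2 (E)-methyl isoeugenol (1,2-dimethoxy-4-[(E)-prop-1-enyl]benzene, 1.5 equiv)
Product: 3 4-[(1E)-1-(3,4-dimethoxyphenyl)prop-1-en-2-yl]-3-methoxyphenol
Conditions: Pd(OAc)2 (2 mol %), P(o-tol)3 (4 mol %), NaOAc (1.5 equiv), DMA, 125 °C, 16 h; recrystallise
Reagents that add atoms: none
Why: Mizoroki–Heck reaction in which the aryl group adds to the methyl-bearing alkene carbon (palladium ends up benzylic), and the single β-hydrogen then leaves by syn elimination after bond rotation, so the (E)-alkene gives the (E)-trisubstituted stilbene with the two aryl groups trans.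

Step 2
Reactants: 3 4-[(1E)-1-(3,4-dimethoxyphenyl)prop-1-en-2-yl]-3-methoxyphenol
Product: 4 4-[(2R)-1-(3,4-dimethoxyphenyl)propan-2-yl]-3-methoxyphenol
Conditions: [Ir(cod)(L*)]BArF (1 mol %), H2 (50 bar), CH2Cl2, rt, 12 h
Reagents that add atoms: none
Why: Iridium–phosphinooxazoline asymmetric hydrogenation of an unfunctionalised (E)-α-methylstilbene, the benchmark substrate class for these catalysts, in which the ligand quadrants fix the alkene face that takes up H2 and so set the (R) centre, while the phenol, the ethers and both arenes stay untouched.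

Step 3
Reactants: 4 4-[(2R)-1-(3,4-dimethoxyphenyl)propan-2-yl]-3-methoxyphenol
Product: 7 2-allyl-4-[(2R)-1-(3,4-dimethoxyphenyl)propan-2-yl]-5-methoxyphenol, via allyl aryl ether 5 (not isolated), via ortho-allyl cyclohexadienone 6 (not isolated)
Conditions: allyl bromide (1.05 equiv), K2CO3 (1.5 equiv), NMP, 50 °C, 3 h; filter off salts; then 200 °C, argon, 3 h
Reagents that add atoms: allyl bromide, C=CCBr
Why: Williamson O-allylation followed by an aromatic Claisen [3,3] shift and tautomerisation, directed to the free ortho carbon para to OMe because the other ortho carbon is blocked by the methoxy methyl group that the branched neighbour pushes toward it (allyl 3,4-dimethoxyphenyl ether behaves the same way), and the remote (R) centre is not involved.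

Step 4
Reactants: 7 2-allyl-4-[(2R)-1-(3,4-dimethoxyphenyl)propan-2-yl]-5-methoxyphenol
Product: 8 (4R)-4-[(2R)-1-(3,4-dimethoxyphenyl)propan-2-yl]-4,5-dimethoxy-2-allylcyclohexa-2,5-dien-1-one
Conditions: ArI* (15 mol %), mCPBA (1.2 equiv, syringe pump over 8 h), MeOH (20 equiv), CH2Cl2/toluene 1:1, −20 °C; aq. Na2S2O3/NaHCO3; chromatography
Reagents that add atoms: methanol, CO
Why: Proposed new method: catalyst-controlled intermolecular para-methoxylative dearomatisation of a 4-alkylphenol, in which mCPBA oxidises the C2-symmetric iodoarene to its trivalent-iodine form, 7 binds to iodine through the phenolic oxygen, the breaking O–I bond must stand perpendicular to ring A so that iodine and its hydrogen-bond-folded lactamide arms cover one ring face (the pocket chooses that face by telling the allyl-bearing ortho carbon from the unsubstituted one), and MeOH attacks C4 from the open face in a concerted vinylogous SN2'-type displacement of the monovalent iodoarene, forming the C4–OMe bond and setting (4R) beside the untouched (R) centre; the low-polarity solvent, −20 °C and the absence of fluorinated alcohols hold back the free phenoxenium path that would erase catalyst control, mCPBA alone does not oxidise 7 at this temperature so there is no uncatalysed background, and its low stationary concentration spares the terminal alkene; the closest known reaction types are the PhI(OAc)2/MeOH para-methoxylation of phenols (no stereocontrol), the chiral-iodoarene-catalysed Kita-type ortho-spirolactonisation and the chiral-iodoarene-catalysed hydroxylative dearomatisation to para-quinols (modest selectivity), and what has not been shown is high face selectivity with an external alcohol at the para carbon.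

**Note on purity:** the side-chain centre is already fixed, so step 4 decides a diastereomer ratio and the C4 epimer is removed on silica. Material from the minor enantiomer of 4 ends up mainly in that epimeric series, which raises the ee of 8.

## Compound list
1 | 4-bromo-3-methoxyphenol | COc1cc(O)ccc1Br | starting material
2 | (E)-methyl isoeugenol, 1,2-dimethoxy-4-[(E)-prop-1-enyl]benzene | C/C=C/c1ccc(OC)c(OC)c1 | starting material
3 | 4-[(1E)-1-(3,4-dimethoxyphenyl)prop-1-en-2-yl]-3-methoxyphenol | C/C(c1ccc(O)cc1OC)=C\c1ccc(OC)c(OC)c1 | intermediate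
4 | 4-[(2R)-1-(3,4-dimethoxyphenyl)propan-2-yl]-3-methoxyphenol | COc1cc(O)ccc1[C@H](C)Cc1ccc(OC)c(OC)c1 | intermediate
5 | 4-allyloxy-1-[(2R)-1-(3,4-dimethoxyphenyl)propan-2-yl]-2-methoxybenzene (not isolated) | C=CCOc1ccc([C@H](C)Cc2ccc(OC)c(OC)c2)c(OC)c1 | intermediate
6 | 6-allyl-4-[(2R)-1-(3,4-dimethoxyphenyl)propan-2-yl]-3-methoxycyclohexa-2,4-dien-1-one, both C6 epimers (not isolated) | C=CCC1C=C([C@H](C)Cc2ccc(OC)c(OC)c2)C(OC)=CC1=O | intermediate
7 | 2-allyl-4-[(2R)-1-(3,4-dimethoxyphenyl)propan-2-yl]-5-methoxyphenol | C=CCc1cc([C@H](C)Cc2ccc(OC)c(OC)c2)c(OC)cc1O | intermediate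
8 | (4R)-4-[(2R)-1-(3,4-dimethoxyphenyl)propan-2-yl]-4,5-dimethoxy-2-allylcyclohexa-2,5-dien-1-one | C=CCC1=C[C@](OC)([C@H](C)Cc2ccc(OC)c(OC)c2)C(OC)=CC1=O | target

**Total step count:** 4 (step 3 is one telescoped operation).
**Longest linear sequence:** 4.

## Steps most likely to fail

**Step 4 (the proposed new step).**
- Risks: partial ionisation to a free phenoxenium ion gives poor face selectivity. Slow epoxidation of the allyl group, attack at an ortho carbon, or spirocyclisation by ring B could also compete.
- Fallback, known chemistry, from 7 back to 8: the C–O bond is made with water and the methyl group is added afterwards.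
  - 7 is oxidised with stoichiometric PhI(OAc)2 in MeCN/H2O at 0 °C. This gives the (4R)-para-quinol F3 and the (4S)-para-quinol F4 without stereocontrol.
  - The two free alcohols are separated on silica.
  - The (4R)-para-quinol F3 is O-methylated with MeI and Ag2O in CH2Cl2 in the dark to give 8.

**Step 1.**
- Risks: slow oxidative addition of the electron-rich bromophenol to zerovalent palladium, some 1,1-diaryl regioisomer, and palladium hydride migration of the double bond.
- Fallback from 1 back to 3: carbonyl addition and dehydration replace the cross-coupling.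
  - 1 is converted with n-BuLi (2.1 equiv, THF, −78 °C) into the O,C-dilithio species.
  - LaCl3·2LiCl is added to suppress enolisation, followed by purchased 1-(3,4-dimethoxyphenyl)propan-2-one (CC(=O)Cc1ccc(OC)c(OC)c1). This gives the tertiary benzylic alcohol F1.
  - Catalytic p-TsOH in warm toluene dehydrates F1 to the thermodynamically preferred (E)-alkene 3, which is purified by recrystallisation.

**Step 3.**
- Risks: some migration to the crowded ortho carbon, re-allylation of 7 by leftover allyl bromide, and allyl-to-propenyl isomerisation at 200 °C.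
- Fallback from 4 back to 7: halogenation and cross-coupling replace the sigmatropic shift.
  - 4 is brominated with NBS (1.0 equiv, MeCN, −30 °C) at the ring A carbon that is ortho to OH and para to OMe, the most activated and most open position. This gives the bromophenol F2.
  - F2 is coupled with allyltributylstannane (Pd(PPh3)4, toluene, 100 °C, Stille allylation) to give 7.

## Further compounds
F1 | step 1 | 4-[1-(3,4-dimethoxyphenyl)-2-hydroxypropan-2-yl]-3-methoxyphenol (racemic) | CC(O)(Cc1ccc(OC)c(OC)c1)c1ccc(O)cc1OC
F2 | step 3 | 2-bromo-4-[(2R)-1-(3,4-dimethoxyphenyl)propan-2-yl]-5-methoxyphenol | COc1cc(O)c(Br)cc1[C@H](C)Cc1ccc(OC)c(OC)c1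
F3 | step 4 | (4R)-4-[(2R)-1-(3,4-dimethoxyphenyl)propan-2-yl]-4-hydroxy-5-methoxy-2-allylcyclohexa-2,5-dien-1-one | C=CCC1=C[C@](O)([C@H](C)Cc2ccc(OC)c(OC)c2)C(OC)=CC1=O
F4 | step 4 | (4S)-4-[(2R)-1-(3,4-dimethoxyphenyl)propan-2-yl]-4-hydroxy-5-methoxy-2-allylcyclohexa-2,5-dien-1-one | C=CCC1=C[C@@](O)([C@H](C)Cc2ccc(OC)c(OC)c2)C(OC)=CC1=O
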